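(All constants stand for no real mixture; the rest is arithmetic.)

Every partner that ends up in product first came out of the solid, so in this closed flask product plus dissolved partner always equals what the solid has delivered, and the chain moves material between those two without changing their sum.

    initiator → 2 initiating radical (k1 = 0.23 s⁻¹)
    starting material + initiating radical → chain carrier (k2 = 1.1 × 10⁶ M⁻¹ s⁻¹)
    partner + chain carrier ⇌ product + initiating radical (K3 = 2.2, k3 = 1.1 × 10⁷ M⁻¹ s⁻¹)
    2 chain carrier → ended chains (k4 = 5 × 10⁷ M⁻¹ s⁻¹)
    solid reagent ⇌ partner, rate k5*(cs5 - [partner]) while solid is left; crystals form when [partner] > cs5 (cs5 = 0.41 mM, k5 = 0.072 s⁻¹)
    starting material ⇌ dormant form (K6 = 2.5, k6 = 0.23 s⁻¹)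

starting material 1.0 mM; solid reagent 3.00 equiv; initiator 1 mol%; time 25 s

- in percentages every species weighs as the starting material in it: one ended chains counts as two
- a step written with two of one species runs at k times the square of its concentration and takes two of it each time
- as a solid, counted per litre of solution: solid reagent
- at the start none of the solid reagent is in solution
- run time (flask): 25 s

* amount of product at 25 s, in percent of the starting material charged
* the change that raises the amount of product at 25 s, in percent of the starting material charged most ("none" if none brings more than 2 percentage points) (delta / eta / none)
* amount of product at 25 s, in percent of the starting material charged, after delta

- delta: doubling the solubility in step 5, all else as stated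
- eta: doubling the dissolution coefficient of step 5, all else as stated

The dissolving rate is the dissolution coefficient times the gap between solubility and [partner], and it is greatest while [partner] stands at zero. Integrating that greatest rate over the time gives what I call the delivery ceiling: coefficient times solubility times time, divided by the charge of starting material, here 73.8%. Turning the question round, a flask whose dissolving set no bound on product would need this ceiling above the full charge, but this flask stands below it, so I hold product at 25 s under 73.8%, however fast the chain runs. Delta and eta each lift the ceiling to 148%, above the charge, so on the ceiling they tie. At equal [partner], though, the dissolving rate under delta exceeds the rate under eta by the coefficient times [partner], and that difference grows as [partner] climbs, so I take delta. My reckoning gives a bound on product and no single figure.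

The forecast gives 35%, then delta as the best change and 50% after it, reasoning that “Doubling the solubility and doubling the dissolution coefficient give the same initial dissolution flux”. It names a figure for product where I have a bound.

The flask gives 29.9% of product at 25 s, 5.1 percentage points below the forecast, with delta bringing 15 points, more than the 11 points of eta, and 45.1% after delta. Its product and its [partner] of 0.235 mM together make 53.4% of the charge, which is 72.4% of the ceiling. In the flask left until 10 s the ceiling is 29.5%, and there product at 18.4% and [partner] at 0.0835 mM make 26.7%, which is 90.5% of that ceiling.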